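**Retrosynthetic overview**
- The route rests on the 4-hydroxy-2H-pyran-3(6H)-one ring O–C5–C6(=O)–C7(OH)=C8–C16. C6, C7, C8 and C16 are read as C2, C3, C4 and C5 of a furan, and the ring oxygen as the oxygen of a C5 carbinol on furan C2.
- The target comes from the C16 lactol by silane reduction and deprotection. The lactol comes from oxidative ring expansion of a 3-MOM-oxy-4-alkyl-2-furyl carbinol. This is the only ring-forming event; the furan itself comes from a tetrahydrofuranone keto ester by dehydrogenation.
- The furyl carbinol comes from carboxylate alkylation (C1 ester) after a catalytic asymmetric vinylogous Mukaiyama aldol on a furan-2-carbaldehyde (C4–C5 bond, sets C5).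
- The aldehyde comes from MOM-directed lithiation/formylation. C9–C10 is made by palladium-catalysed coupling of a furylmethyl bromide with an E-alkenylzirconocene. The alkyne for it comes from methyl (S)-3-hydroxybutanoate (C13 from the pool, C12 by Fráter–Seebach methylation).

Key step: step 16

Assumption: atom numbers follow the monic acid skeleton (C1 enoate carbonyl, C5 ring CH, C6 ketone, C7 enol carbon, C8 ring carbon bearing C9, C16 ring OCH2, C12/C13 side-chain stereocentres); the target is taken as the drawn C7-enol tautomer (5S,12R,13S; 2E,10E). Commercial 6-bromohexanoic acid and methyl 3-methylbut-2-enoate are used as starting materials.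

**Route**

Step 1
Reactants: 1 methyl 4-oxotetrahydrofuran-3-carboxylate
Product: 2 methyl 4-hydroxyfuran-3-carboxylate (may sit partly as its 4-oxo-4,5-dihydro tautomer)
Conditions: DDQ (1.1 equiv), 1,4-dioxane, 90 °C
Reagents that add atoms: none
Why: DDQ dehydrogenation of an enolisable β-keto ester, in which hydride is taken from the ring CH2 next to oxygen and β to the ketone, and the resulting furanone should tautomerise to the ester-hydrogen-bonded hydroxyfuran.

Step 2
Reactants: 2 methyl 4-hydroxyfuran-3-carboxylate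
Product: 3 methyl 4-(methoxymethoxy)furan-3-carboxylate
Conditions: MOMCl (1.5 equiv), iPr2NEt (2 equiv), CH2Cl2, 0 °C to rt
Reagents that add atoms: chloromethyl methyl ether (MOMCl), COCCl
Why: O-alkylation of the acidic furanol with a hard electrophile locks the aromatic tautomer and installs the group that later directs lithiation and masks the C7 oxygen.

Step 3
Reactants: 3 methyl 4-(methoxymethoxy)furan-3-carboxylate
Product: 4 [4-(methoxymethoxy)furan-3-yl]methanol
Conditions: iBu2AlH (2.5 equiv), CH2Cl2, −78 to 0 °C; aq potassium sodium tartrate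
Reagents that add atoms: none
Why: standard aluminium hydride reduction of an aryl ester to the primary alcohol, leaving the MOM acetal untouched.

Step 4
Reactants: 4 [4-(methoxymethoxy)furan-3-yl]methanol
Product: 5 3-(bromomethyl)-4-(methoxymethoxy)furan
Conditions: CBr4 (1.2 equiv), PPh3 (1.25 equiv), CH2Cl2, 0 °C; filtered through neutral alumina and used at once
Reagents that add atoms: tetrabromomethane, BrC(Br)(Br)Br
Why: Appel reaction under neutral conditions converts the furylmethyl alcohol into the bromide without acid that would harm the MOM group or the furan.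

Step 5
Reactants: 6 methyl (S)-3-hydroxybutanoate
Product: 8 methyl (2S,3S)-3-hydroxy-2-methylbutanoate, via dilithium dianion 7 (not isolated)
Conditions: LiN(iPr)2 (LDA, 2.2 equiv), THF, −78 to −20 °C; MeI (1.5 equiv), DMPU, −78 to 0 °C; H2O
Reagents that add atoms: iodomethane, CI
Why: Fráter–Seebach alkylation, in which the lithium-chelated alkoxide enolate is methylated on the face away from the C3 methyl, so the anti (2S,3S) ester (future C12 and C13) should form.

Step 6
Reactants: 8 methyl (2S,3S)-3-hydroxy-2-methylbutanoate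
Product: 9 methyl (2S,3S)-3-(tert-butyldimethylsilyloxy)-2-methylbutanoate
Conditions: TBSCl (1.2 equiv), imidazole (2.5 equiv), DMF, rt
Reagents that add atoms: tert-butyldimethylsilyl chloride, CC(C)(C)[Si](C)(C)Cl
Why: routine silylation of a secondary alcohol; the TBS ether survives every later step up to step 18.

Step 7
Reactants: 9 methyl (2S,3S)-3-(tert-butyldimethylsilyloxy)-2-methylbutanoate
Product: 10 (2S,3S)-3-(tert-butyldimethylsilyloxy)-2-methylbutanal
Conditions: iBu2AlH (1.1 equiv), CH2Cl2, −78 °C; MeOH, then aq potassium sodium tartrate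
Reagents that add atoms: none
Why: partial reduction of a β-silyloxy methyl ester stops at the aluminium hemiacetal at −78 °C and releases the aldehyde on work-up without touching the α-stereocentre.

Step 8
Reactants: 10 (2S,3S)-3-(tert-butyldimethylsilyloxy)-2-methylbutanal
Product: 11 (3R,4S)-4-(tert-butyldimethylsilyloxy)-3-methylpent-1-yne
Conditions: dimethyl (1-diazo-2-oxopropyl)phosphonate (1.3 equiv), K2CO3 (2 equiv), MeOH, 0 °C to rt
Reagents that add atoms: dimethyl (1-diazo-2-oxopropyl)phosphonate, COP(=O)(OC)C(=[N+]=[N-])C(C)=O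
Why: Ohira–Bestmann homologation gives the terminal alkyne under carbonate conditions mild enough that the α-methyl centre should not epimerise at 0 °C.

Step 9
Reactants: 11 (3R,4S)-4-(tert-butyldimethylsilyloxy)-3-methylpent-1-yne; 5 3-(bromomethyl)-4-(methoxymethoxy)furan
Product: 13 3-(methoxymethoxy)-4-[(2E,4R,5S)-5-(tert-butyldimethylsilyloxy)-4-methylhex-2-en-1-yl]furan, via alkenylzirconocene chloride 12 (not isolated)
Conditions: Cp2Zr(H)Cl (1.2 equiv), THF, rt, 30 min; then 5, Pd(PPh3)4 (5 mol %), THF, rt
Reagents that add atoms: none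
Why: syn-hydrozirconation places zirconium on the terminal carbon with E geometry, and Negishi-type coupling (oxidative addition of the furylmethyl bromide to zerovalent palladium, transmetallation, reductive elimination) should form C9–C10 with retention of the alkene geometry.

Step 10
Reactants: 13 3-(methoxymethoxy)-4-[(2E,4R,5S)-5-(tert-butyldimethylsilyloxy)-4-methylhex-2-en-1-yl]furan
Product: 15 3-(methoxymethoxy)-4-[(2E,4R,5S)-5-(tert-butyldimethylsilyloxy)-4-methylhex-2-en-1-yl]furan-2-carbaldehyde, via 2-lithiofuran 14 (not isolated)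
Conditions: n-BuLi (1.1 equiv), THF, −78 °C, 45 min; DMF (3 equiv), −78 to 0 °C; H2O
Reagents that add atoms: N,N-dimethylformamide, CN(C)C=O
Why: directed ortho-metalation, in which the furan α-position flanked by the ring oxygen and the MOM ether is lithiated faster than the other α-position or the C9 methylene, and DMF then delivers the formyl group.

Step 11
Reactants: 16 methyl 3-methylbut-2-enoate
Product: 18 tert-butyl[(1-methoxy-3-methylbuta-1,3-dien-1-yl)oxy]dimethylsilane, via lithium dienolate 17 (not isolated)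
Conditions: LiN(iPr)2 (LDA, 1.1 equiv), THF, −78 °C; TBSCl (1.2 equiv), DMPU, −78 °C to rt; distillation
Reagents that add atoms: tert-butyldimethylsilyl chloride, CC(C)(C)[Si](C)(C)Cl
Why: γ-deprotonation of the enoate and O-silylation give the silyl dienolate; a simple methyl ester is used because selective dienolate formation from an ester that already carried the hexanoate chain would not be possible.

Step 12
Reactants: 15 the furan-2-carbaldehyde; 18 the silyl dienolate
Product: 19 methyl (2E,5S)-5-hydroxy-5-{3-(methoxymethoxy)-4-[(2E,4R,5S)-5-(tert-butyldimethylsilyloxy)-4-methylhex-2-en-1-yl]furan-2-yl}-3-methylpent-2-enoate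
Conditions: SiCl4 (1.1 equiv), (S,S)-bisphosphoramide (5 mol %; two binaphthyl-2,2'-diamine phosphoramide units joined by an N,N'-dimethylpentane-1,5-diamine tether), iPr2NEt (10 mol %), 18 (1.2 equiv), CH2Cl2, −78 °C; aq NaHCO3
Reagents that add atoms: none
Why: Lewis-base-catalysed vinylogous Mukaiyama aldol, in which the chiral phosphoramide-bound trichlorosilyl cation activates the aldehyde and the dienolate attacks through its γ-carbon in an open transition state; the (S,S)-catalyst is chosen to expose the Si face of the formyl group (the (R,R)-antipode favours the Re face of aryl aldehydes), which sets C5 as (S), and the s-trans dienolate should give the 2E enoate.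

Step 13
Reactants: 19 the methyl ester
Product: 20 (2E,5S)-5-hydroxy-5-{3-(methoxymethoxy)-4-[(2E,4R,5S)-5-(tert-butyldimethylsilyloxy)-4-methylhex-2-en-1-yl]furan-2-yl}-3-methylpent-2-enoic acid
Conditions: LiOH (4 equiv), THF/MeOH/H2O (3:1:1), rt; AcOH to pH 5, 0 °C; used directly
Reagents that add atoms: lithium hydroxide, [Li+].[OH-]
Why: saponification of the conjugated methyl ester leaves the silyl ether, MOM acetal and E-alkenes alone, and the weakly acidic work-up spares the acid-labile electron-rich furyl carbinol.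

Step 14
Reactants: 21 6-bromohexanoic acid
Product: 22 2-(trimethylsilyl)ethyl 6-bromohexanoate
Conditions: 2-(trimethylsilyl)ethanol (1.1 equiv), DCC (1.1 equiv), DMAP (0.1 equiv), CH2Cl2, 0 °C to rt
Reagents that add atoms: 2-(trimethylsilyl)ethanol, C[Si](C)(C)CCO
Why: Steglich esterification protects the terminal carboxyl as an ester that is later removed by acid without base.

Step 15
Reactants: 20 the hydroxy acid; 22 2-(trimethylsilyl)ethyl 6-bromohexanoate
Product: 23 6-oxo-6-[2-(trimethylsilyl)ethoxy]hexyl (2E,5S)-5-hydroxy-5-{3-(methoxymethoxy)-4-[(2E,4R,5S)-5-(tert-butyldimethylsilyloxy)-4-methylhex-2-en-1-yl]furan-2-yl}-3-methylpent-2-enoate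
Conditions: Cs2CO3 (1.2 equiv), 22 (1.3 equiv), DMF, rt
Reagents that add atoms: none
Why: SN2 alkylation of the caesium carboxylate by the primary bromide is chemoselective over the free secondary C5 hydroxyl, which must stay free for the ring expansion.

Step 16
Reactants: 23 the C5 furyl carbinol
Product: 25 6-oxo-6-[2-(trimethylsilyl)ethoxy]hexyl (2E)-4-{(2S)-6-hydroxy-4-(methoxymethoxy)-5-[(2E,4R,5S)-5-(tert-butyldimethylsilyloxy)-4-methylhex-2-en-1-yl]-3-oxo-3,6-dihydro-2H-pyran-2-yl}-3-methylbut-2-enoate (both C16 anomers), via cis-enedione 24 (not isolated)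
Conditions: NBS (1.05 equiv), NaHCO3 (2 equiv), NaOAc (1 equiv), THF/H2O (4:1), 0 °C, dark, 20 min; aq Na2S2O3
Reagents that add atoms: water, O
Why: Achmatowicz rearrangement, in which electrophilic bromine from NBS attacks an α-carbon of the alkoxyfuran, water adds at the other α-carbon, and loss of HBr opens the 2,5-dioxygenated dihydrofuran to the cis-enedione 24, whose C5 hydroxyl adds to the C16 aldehyde. The closest known reaction type is the NBS/water oxidative ring expansion of 2-furylcarbinols to 6-hydroxy-2H-pyran-3(6H)-ones. The pyranone ring closes by 6-exo-trig hemiacetalisation (O–C16 bond), which is possible only because the furan hands on the cis arrangement of C6 and C16 across C7=C8. No stereocentre is set under control: C5 keeps its (S) configuration because none of its bonds is touched, and the new C16 lactol centre forms as an anomeric mixture that step 17 erases. The step needs chemoselectivity for the furan over the C2=C3 and C10=C11 alkenes; the 3-alkoxy group secures it by making the furan much the most electron-rich π system, while the enoate is deactivated and the 1,2-disubstituted alkene is unactivated. The MOM ether also holds the C7 oxygen as an enol ether on the C8 side, so no diketone tautomers arise, and the bicarbonate buffer keeps HBr away from the MOM and TBS groups.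

Step 17
Reactants: 25 the C16 lactol
Product: 26 6-oxo-6-[2-(trimethylsilyl)ethoxy]hexyl (2E)-4-{(2S)-4-(methoxymethoxy)-5-[(2E,4R,5S)-5-(tert-butyldimethylsilyloxy)-4-methylhex-2-en-1-yl]-3-oxo-3,6-dihydro-2H-pyran-2-yl}-3-methylbut-2-enoate
Conditions: Et3SiH (5 equiv), CF3CO2H (10 equiv), CH2Cl2, −40 °C; aq NaHCO3 at −40 °C
Reagents that add atoms: none
Why: ionic hydrogenation of a lactol, in which acid ionises C16–OH to an oxocarbenium ion stabilised through C8=C7–OMOM and silane hydride should add at the less hindered C16 terminus to give the conjugated α-alkoxy enone, with no base present that could remove the C5 proton.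

Step 18
Reactants: 26 the silyl-protected pyranone
Product: 27 6-oxo-6-[2-(trimethylsilyl)ethoxy]hexyl (2E)-4-{(2S)-5-[(2E,4R,5S)-5-hydroxy-4-methylhex-2-en-1-yl]-4-(methoxymethoxy)-3-oxo-3,6-dihydro-2H-pyran-2-yl}-3-methylbut-2-enoate
Conditions: HF·pyridine, pyridine, THF, 0 °C to rt
Reagents that add atoms: none
Why: buffered HF cleaves the secondary TBS ether while the MOM enol ether and the trimethylsilylethyl ester stay, and the medium is never basic, so the C5 centre α to the C6 ketone is not at risk.

Step 19
Reactants: 27 the MOM ether / trimethylsilylethyl ester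
Product: 28 6,7-diketothiomarinolic acid C6, 6-{[(2E)-4-{(2S)-4-hydroxy-5-[(2E,4R,5S)-5-hydroxy-4-methylhex-2-en-1-yl]-3-oxo-3,6-dihydro-2H-pyran-2-yl}-3-methylbut-2-enoyl]oxy}hexanoic acid
Conditions: CF3CO2H/CH2Cl2/H2O (10:30:1), 0 °C to rt; evaporation; MeOH/H2O, rt; reversed-phase chromatography
Reagents that add atoms: none
Why: acidolysis cleaves the MOM acetal at its O–CH2–O carbon and fragments the 2-(trimethylsilyl)ethyl ester by β-silyl-assisted loss of ethene, so both the C7 enol and the carboxylic acid are released without enolate chemistry, and the aqueous methanol treatment should solvolyse any trifluoroacetate formed at C13.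

**Compound list**

1 | methyl 4-oxotetrahydrofuran-3-carboxylate | O=C1COCC1C(=O)OC | starting material
2 | methyl 4-hydroxyfuran-3-carboxylate | COC(=O)c1cocc1O | intermediate
3 | methyl 4-(methoxymethoxy)furan-3-carboxylate | COCOc1cocc1C(=O)OC | intermediate
4 | [4-(methoxymethoxy)furan-3-yl]methanol | COCOc1cocc1CO | intermediate
5 | 3-(bromomethyl)-4-(methoxymethoxy)furan | COCOc1cocc1CBr | intermediate
6 | methyl (S)-3-hydroxybutanoate | C[C@H](O)CC(=O)OC | starting material
7 | dilithium alkoxide enolate of 6 | C[C@H]([O-])/C=C(\[O-])OC.[Li+].[Li+] | intermediate (not isolated)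
8 | methyl (2S,3S)-3-hydroxy-2-methylbutanoate | C[C@H](O)[C@H](C)C(=O)OC | intermediate
9 | methyl (2S,3S)-3-(tert-butyldimethylsilyloxy)-2-methylbutanoate | C[C@H](O[Si](C)(C)C(C)(C)C)[C@H](C)C(=O)OC | intermediate
10 | (2S,3S)-3-(tert-butyldimethylsilyloxy)-2-methylbutanal | C[C@H](O[Si](C)(C)C(C)(C)C)[C@H](C)C=O | intermediate
11 | (3R,4S)-4-(tert-butyldimethylsilyloxy)-3-methylpent-1-yne | C[C@H](O[Si](C)(C)C(C)(C)C)[C@H](C)C#C | intermediate
12 | chloro[(1E,3R,4S)-4-(tert-butyldimethylsilyloxy)-3-methylpent-1-en-1-yl]zirconocene (cyclopentadienyl rings drawn σ-bonded) | C[C@H](O[Si](C)(C)C(C)(C)C)[C@H](C)/C=C/[Zr](Cl)(C1C=CC=C1)C1C=CC=C1 | intermediate (not isolated)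
13 | 3-(methoxymethoxy)-4-[(2E,4R,5S)-5-(tert-butyldimethylsilyloxy)-4-methylhex-2-en-1-yl]furan | COCOc1cocc1C/C=C/[C@@H](C)[C@H](C)O[Si](C)(C)C(C)(C)C | intermediate
14 | 2-lithio derivative of 13 (lithium on the furan carbon between the ring oxygen and the MOM-oxy carbon) | [Li]c1occ(C/C=C/[C@@H](C)[C@H](C)O[Si](C)(C)C(C)(C)C)c1OCOC | intermediate (not isolated)
15 | 3-(methoxymethoxy)-4-[(2E,4R,5S)-5-(tert-butyldimethylsilyloxy)-4-methylhex-2-en-1-yl]furan-2-carbaldehyde | O=Cc1occ(C/C=C/[C@@H](C)[C@H](C)O[Si](C)(C)C(C)(C)C)c1OCOC | intermediate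
16 | methyl 3-methylbut-2-enoate | CC(C)=CC(=O)OC | starting material
17 | lithium dienolate of 16 | C=C(C)C=C([O-])OC.[Li+] | intermediate (not isolated)
18 | tert-butyl[(1-methoxy-3-methylbuta-1,3-dien-1-yl)oxy]dimethylsilane | C=C(C)C=C(OC)O[Si](C)(C)C(C)(C)C | intermediate
19 | methyl (2E,5S)-5-hydroxy-5-{3-(methoxymethoxy)-4-[(2E,4R,5S)-5-(tert-butyldimethylsilyloxy)-4-methylhex-2-en-1-yl]furan-2-yl}-3-methylpent-2-enoate | C/C(=C\C(=O)OC)C[C@H](O)c1occ(C/C=C/[C@@H](C)[C@H](C)O[Si](C)(C)C(C)(C)C)c1OCOC | intermediate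
20 | (2E,5S)-5-hydroxy-5-{3-(methoxymethoxy)-4-[(2E,4R,5S)-5-(tert-butyldimethylsilyloxy)-4-methylhex-2-en-1-yl]furan-2-yl}-3-methylpent-2-enoic acid | C/C(=C\C(=O)O)C[C@H](O)c1occ(C/C=C/[C@@H](C)[C@H](C)O[Si](C)(C)C(C)(C)C)c1OCOC | intermediate
21 | 6-bromohexanoic acid | OC(=O)CCCCCBr | starting material
22 | 2-(trimethylsilyl)ethyl 6-bromohexanoate | C[Si](C)(C)CCOC(=O)CCCCCBr | intermediate
23 | 6-oxo-6-[2-(trimethylsilyl)ethoxy]hexyl (2E,5S)-5-hydroxy-5-{3-(methoxymethoxy)-4-[(2E,4R,5S)-5-(tert-butyldimethylsilyloxy)-4-methylhex-2-en-1-yl]furan-2-yl}-3-methylpent-2-enoate (key-step precursor) | C/C(=C\C(=O)OCCCCCC(=O)OCC[Si](C)(C)C)C[C@H](O)c1occ(C/C=C/[C@@H](C)[C@H](C)O[Si](C)(C)C(C)(C)C)c1OCOC | intermediate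
24 | ring-opened hydroxy enedione: C5 carbinol, C6 ketone, C7(OMOM)=C8 with the C6 acyl and C16 formyl groups cis | C/C(=C\C(=O)OCCCCCC(=O)OCC[Si](C)(C)C)C[C@H](O)C(=O)/C(OCOC)=C(\C=O)C/C=C/[C@@H](C)[C@H](C)O[Si](C)(C)C(C)(C)C | intermediate (not isolated)
25 | 6-oxo-6-[2-(trimethylsilyl)ethoxy]hexyl (2E)-4-{(2S)-6-hydroxy-4-(methoxymethoxy)-5-[(2E,4R,5S)-5-(tert-butyldimethylsilyloxy)-4-methylhex-2-en-1-yl]-3-oxo-3,6-dihydro-2H-pyran-2-yl}-3-methylbut-2-enoate (anomeric mixture; key-step product) | C/C(=C\C(=O)OCCCCCC(=O)OCC[Si](C)(C)C)C[C@@H]1OC(O)C(C/C=C/[C@@H](C)[C@H](C)O[Si](C)(C)C(C)(C)C)=C(OCOC)C1=O | intermediate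
26 | 6-oxo-6-[2-(trimethylsilyl)ethoxy]hexyl (2E)-4-{(2S)-4-(methoxymethoxy)-5-[(2E,4R,5S)-5-(tert-butyldimethylsilyloxy)-4-methylhex-2-en-1-yl]-3-oxo-3,6-dihydro-2H-pyran-2-yl}-3-methylbut-2-enoate | C/C(=C\C(=O)OCCCCCC(=O)OCC[Si](C)(C)C)C[C@@H]1OCC(C/C=C/[C@@H](C)[C@H](C)O[Si](C)(C)C(C)(C)C)=C(OCOC)C1=O | intermediate
27 | 6-oxo-6-[2-(trimethylsilyl)ethoxy]hexyl (2E)-4-{(2S)-5-[(2E,4R,5S)-5-hydroxy-4-methylhex-2-en-1-yl]-4-(methoxymethoxy)-3-oxo-3,6-dihydro-2H-pyran-2-yl}-3-methylbut-2-enoate | C/C(=C\C(=O)OCCCCCC(=O)OCC[Si](C)(C)C)C[C@@H]1OCC(C/C=C/[C@@H](C)[C@H](C)O)=C(OCOC)C1=O | intermediate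
28 | 6,7-diketothiomarinolic acid C6 | C/C(=C\C(=O)OCCCCCC(=O)O)C[C@@H]1OCC(C/C=C/[C@@H](C)[C@H](C)O)=C(O)C1=O | target

**Step count**
Total: 19 steps. Longest linear sequence: 13 steps (steps 1–4, 9, 10, 12, 13, 15–19 from 1; the branch from 6 through steps 5–8 is equally long).

**Steps most likely to fail**

1. Step 16 (ring expansion). What may go wrong: bromination or bromohydrin formation at the C10=C11 alkene, or capture of the brominated furan cation by water at the MOM-bearing carbon with loss of the MOM group instead of 2,5-dioxygenation. Fallback: set out from 23 and replace electrophilic halogen by a cycloaddition that can only engage furan C2 and C5. Dye-sensitised photooxygenation (O2, tetraphenylporphyrin, visible light, CH2Cl2, −78 °C) should add singlet oxygen across the alkoxyfuran much faster than it reacts with the two alkenes, giving the bicyclic 2,5-endoperoxide F1. Me2S at −78 °C to rt reduces the O–O bond and releases the cis-enedione 24, which closes to lactol 25, where the route is rejoined.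

2. Step 12 (asymmetric vinylogous aldol). What may go wrong: poor facial selectivity because the ortho MOM-oxy group competes for the silicon cation, attack through the α-carbon of the dienolate, or ionisation of the electron-rich furyl carbinol silyl ether under SiCl4. Fallback: set out from 15 and build C5 and the enoate in separate, reagent-controlled operations.
   - Brown allylation with (−)-Ipc2B(allyl) (the antipode from (+)-α-pinene, expected to add to the Si face; Et2O, −78 °C; ethanolamine work-up) gives the (S)-homoallylic alcohol F2.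
   - TESCl/imidazole gives the triethylsilyl ether F3.
   - Tsuji–Wacker oxidation of the terminal alkene (PdCl2 10 mol %, CuCl, O2, DMF/H2O, rt) gives the methyl ketone F4.
   - Horner–Wadsworth–Emmons olefination with the phosphonate F5 (from diethylphosphonoacetic acid, Cs2CO3 and bromide 22 in DMF; NaH, THF, 0 °C to rt) gives, after chromatographic removal of the 2Z isomer, the silyl ether F6.
   - Buffered HF·pyridine at 0 °C removes the triethylsilyl group in the presence of the TBS ether and returns to the route at 23; steps 13 and 15 are then not needed.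

3. Step 17 (lactol reduction). What may go wrong: hydride delivery to C7 instead of C16, loss of the C5 proton from the long-lived oxocarbenium ion with erosion of the C5 configuration, or premature MOM cleavage. Fallback: set out from 25 and change from a cationic to a palladium π-allyl pathway. Acetylation (Ac2O, pyridine, DMAP cat., CH2Cl2, 0 °C) gives the anomeric acetate F7. Pd(PPh3)4 (5 mol %) with Bu3SnH (1.2 equiv, slow addition) in THF at rt should ionise it to the π-allyl complex spanning C16–C8–C7 and deliver hydride from palladium to the less substituted C16 terminus under neutral conditions, returning to the route at 26.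

**Further compounds**
F1 | step 16 | 2,5-endoperoxide of 23 (O–O bridge between furan C2 and C5, 2,3,7-trioxabicyclo[2.2.1]hept-5-ene core) | C/C(=C\C(=O)OCCCCCC(=O)OCC[Si](C)(C)C)C[C@H](O)C12OOC(O1)C(C/C=C/[C@@H](C)[C@H](C)O[Si](C)(C)C(C)(C)C)=C2OCOC
F2 | step 12 | (1S)-1-{3-(methoxymethoxy)-4-[(2E,4R,5S)-5-(tert-butyldimethylsilyloxy)-4-methylhex-2-en-1-yl]furan-2-yl}but-3-en-1-ol | C=CC[C@H](O)c1occ(C/C=C/[C@@H](C)[C@H](C)O[Si](C)(C)C(C)(C)C)c1OCOC
F3 | step 12 | triethylsilyl ether of F2 | C=CC[C@H](O[Si](CC)(CC)CC)c1occ(C/C=C/[C@@H](C)[C@H](C)O[Si](C)(C)C(C)(C)C)c1OCOC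
F4 | step 12 | (4S)-4-{3-(methoxymethoxy)-4-[(2E,4R,5S)-5-(tert-butyldimethylsilyloxy)-4-methylhex-2-en-1-yl]furan-2-yl}-4-(triethylsilyloxy)butan-2-one | CC(=O)C[C@H](O[Si](CC)(CC)CC)c1occ(C/C=C/[C@@H](C)[C@H](C)O[Si](C)(C)C(C)(C)C)c1OCOC
F5 | step 12 | 6-oxo-6-[2-(trimethylsilyl)ethoxy]hexyl (diethoxyphosphoryl)acetate | CCOP(=O)(CC(=O)OCCCCCC(=O)OCC[Si](C)(C)C)OCC
F6 | step 12 | C5 O-triethylsilyl ether of 23 | C/C(=C\C(=O)OCCCCCC(=O)OCC[Si](C)(C)C)C[C@H](O[Si](CC)(CC)CC)c1occ(C/C=C/[C@@H](C)[C@H](C)O[Si](C)(C)C(C)(C)C)c1OCOC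
F7 | step 17 | C16 O-acetate of 25 (anomeric mixture) | C/C(=C\C(=O)OCCCCCC(=O)OCC[Si](C)(C)C)C[C@@H]1OC(OC(C)=O)C(C/C=C/[C@@H](C)[C@H](C)O[Si](C)(C)C(C)(C)C)=C(OCOC)C1=O
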